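## The problem

Compound 14 is a longipinane diester. A verbenone-like bicyclo[3.1.1]hept-2-en-1-one (C1, C2=C3, C4, C11, with C5 and C10 as the one-carbon bridges) has its two bridges joined, on the side away from the enone, by the chain C6–C7–C8–C9, so that a cyclobutane (C4–C5–C11–C10), a cyclohexenone and a cycloheptane share C5, C10 and C11. The cyclobutane carries four contiguous stereocentres (C4, C5, C11 and the quaternary C10). The cage locks them to one another, so they amount to one choice of absolute sense, but they must be created together with a strained ring that stepwise enolate or cation chemistry does not close readily. The ester carbinols C7 and C9 are trans across C8 and both neopentyl; C9–O lies on the side of bridgehead C4 and C7–O on the side of bridgehead C11. The strip C6–C10 sits in a local mirror plane of the bicyclo[4.1.1]octane half (the C10 methyl and C5–H lie in it), and its two faces differ only in whether the flanking bridgehead leads on to C3–CH3 or to C1=O. The core centres are therefore expected to bias C7 and C9 only weakly: one carbinol needs a reagent or an enzyme to set it, and the other can be relayed from the first across the 1,3-distance. The fragile elements are the angelates (Z to E isomerisation to tiglates under nucleophilic catalysis, acid, base or long heating), the cyclobutane next to any cationic centre (Wagner–Meerwein ring expansion), β-oxygenated ketone intermediates (retro-aldol, elimination) and the light-sensitive bridged enone. The enabling feature is that the fifteen skeletal carbons, with methyls on C3 and C10 and two on C6, form an unbroken head-to-tail farnesyl chain in which C5–C6, C5–C11 and C4–C10 are the farnesyl 1,11-, 1,6- and 2,7-bonds and C2=C3 is the alkene left when that cation cascade ends. The complete hydrocarbon tricycle is therefore (+)-α-longipinene 4, the product of one terpene-cyclase reaction of farnesyl diphosphate 3.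

## Retrosynthesis

**14 to 11 and 12.** The two ester C–O bonds are cut first, giving diol 11 and angelic acid 12 (activated as mixed anhydride 13). Carrying a Z-enoate through oxidations, a hydride reduction and a copper-catalysed conjugate addition would invite isomerisation or conjugate attack, so acylation is placed last. The forward step must acylate two neopentyl alcohols without Z to E leakage.

**11 to 10.** The C7–H bond is cut, so the C7 carbinol becomes a ketone in β-hydroxy ketone 10. Because the ring faces are nearly equivalent, an external hydride would not choose well. A hydride delivered from the C9 oxygen must enter C7 from the C4 side and leaves the new hydroxyl on the C11 side, which is the trans-1,3 relationship of 14. The precursor has one stereocentre fewer, and that one is set by relay.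

**10 to 8.** The C9–O bond is cut back to the C8=C9 enone of dienedione 8 (through boronate 9). Conjugate borylation is preferred to nucleophilic epoxidation or oxa-Michael addition because a chiral bisphosphine on copper can choose the face; this is the one place where the substrate cannot be trusted to do so. The forward reaction must also leave the β,β-disubstituted C2=C3 enone alone.

**8 to 6 to 5.** The C8=C9 unsaturation and the C7 carbonyl are traced to carbinol 6 (through saturated diketone 7), and the C7–O bond of 6 to a C–H bond of enone 5. Only one remote C–H hydroxylation is asked of a P450 instead of two, and only its site matters, since C7 becomes sp2 at once. Hydroxylation at C9 would serve equally through the mirror-image relay, so only C8 is a dead end. C7 is flanked by quaternary C6, so enolisation and dehydrogenation can go in one direction only.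

**5 to 4.** The C1 carbonyl is removed, leaving (+)-α-longipinene 4. The enone is installed before the hydroxylation because it deactivates the C1–C4 region and the alkene toward the P450 and gives the enzyme a polar anchor. C1 is the only allylic methylene of 4.

**4 to 3.** The three ring bonds C5–C6, C5–C11 and C4–C10 are cut together, unfolding the tricycle to achiral, acyclic (2E,6E)-farnesyl diphosphate 3. No other disconnection removes all three rings, the cyclobutane and four stereocentres at once, and it delivers every skeletal carbon at its final oxidation level (C10 methyl, C6 gem-dimethyl, C2=C3). The forward reaction needs a class 1 sesquiterpene cyclase that steers the longipinyl cation to the C2-deprotonated product of the (4R,5R,10S,11R) series.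

**3 to 2 to 1.** The C1–O–P bond and then the C–Cl bond are cut back to commercial (2E,6E)-farnesol 1. Allylic chloride 2 is the standard electrophile for diphosphate, and both steps must keep the 2E geometry.

## Roads not taken

**Alternative 1:** The cyclobutane bonds C4–C10 and C5–C11 are cut photochemically, leading to the ten-membered (2E,8E)-dienone A1 that already carries the C7 and C9 silyl ethers. Forward, irradiation at 350–370 nm (or thioxanthone sensitisation) excites the C1 enone; C10 bonds to C4 first (five-membered closure), then C11 to C5, giving the crossed adduct A2, a bicyclo[2.1.1]hexan-2-one inside the seven-membered ring. A one-carbon ring expansion and dehydrogenation must then create C2 and the C2=C3 enone.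
- Merits: the two carbinols are made by acyclic carbonyl chemistry before any ring exists, so no C–H oxidation is needed, and the route is abiotic. In this respect it is better than the chosen plan, whose weakest part is the late oxygenation.
- Weak points: A1 is a pentasubstituted ten-membered ring with two E alkenes that has to be closed first. A triplet enone in a medium ring isomerises and can give the straight adduct. Facial control must be transmitted from C7 and C9 through a flexible ring. A2 lacks C2, and inserting it between C1 and C3 of a strained ketone whose two α-carbons are both tertiary is a regiochemical gamble; the C3 centre made in the photoreaction is then discarded.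
- Comparison: the chosen plan sets against the oxygenation advantage a complete C15 skeleton, C2 included, with all four core centres, in one step from a commercial alcohol, followed only by redox and acylation steps.

**Alternative 2:** The C8–C9 bond is cut by a retro-aldol, giving the seco keto aldehyde A3 (C7 methyl ketone on the C6 gem-dimethyl carbon, C9 aldehyde on C10). Forward, the diisopinocampheylboron enolate (Ipc2BOTf, iPr2NEt) of the methyl ketone adds to the aldehyde and closes the seven-membered ring across the cyclobutane diagonal to give A4.
- Merits: A4 is the same molecule as compound 10, so from there the two routes are identical (steps 8 and 9). The C9 carbinol is set by a reagent, the C7 oxygen is in place from the start, and no enzyme is needed; independence from biocatalyst availability is a real advantage.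
- Weak points: all the difficulty of the core is moved into A3. It is a fully substituted bridged enone with four cyclobutane stereocentres, a quaternary carbon bearing a formyl group and a tertiary carbon bearing a tert-alkyl ketone, and no short access to it is apparent. Methyl-ketone aldols with this boron reagent usually give modest induction, the aldehyde is α-quaternary, and the product is retro-aldol-prone.
- Comparison: the chosen plan reaches the same compound 10 in four operations from the cyclase product (steps 4–7), with the cage built by the enzyme.

**Alternative 3:** The bonds C5–C6 and C9–C10 are cut, giving the ring-fused bicyclobutane ester A5 and the bis-siloxydiene A6. Forward, under TMSOTf or Sc(OTf)3 the diene terminus C6 adds to bridgehead C5, and the silyl ketene acetal formed at C10 closes on the C9 oxocarbenium ion, giving A7 with the seven-membered ring, the C7 ketone and the C9 silyl ether.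
- Merits: it is convergent, builds the seven-membered ring and both oxygens in one step, and takes the cyclobutane from stored strain. Convergence and oxygenation are better handled here than in the chosen plan.
- Weak points: A5 is an enantiopure tricyclic bicyclobutane that must itself be made. The nucleophilic carbon C6 is fully substituted and must bond to a bridgehead, creating adjacent tertiary and quaternary centres. The C9 configuration depends on an ordered transition state. Afterwards the C10 ester must be reduced to methyl, the C1 ketal removed, C2=C3 introduced and C7 reduced, a long series of oxidation-level corrections.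
- Comparison: the cyclase delivers C10 methyl and C2=C3 correctly from the outset, which the chosen plan sets against the convergence of this road.

Key step: step 3

Assumption: a recombinant α-longipinene synthase of the (4R,5R,10S,11R) series and a P450 BM3 variant that hydroxylates C7 of 5 are taken to be obtainable by expression and panel screening. The C7 epimer formed in step 5 is immaterial because that centre is erased in step 6 (6 is drawn as 7S).

## Route

Step 1
Reactants: 1 (2E,6E)-farnesol
Product: 2 (2E,6E)-farnesyl chloride
Conditions: NCS, Me2S, CH2Cl2, −40 to 0 °C
Reagents that add atoms: N-chlorosuccinimide, O=C1CCC(=O)N1Cl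
Why: Corey–Kim-type chlorination; the alkoxysulfonium salt of the primary allylic alcohol is displaced by chloride in an SN2 reaction, without allylic transposition or loss of the 2E geometry, as is usual for geraniol and farnesol.

Step 2
Reactants: 2 (2E,6E)-farnesyl chloride
Product: 3 (2E,6E)-farnesyl diphosphate as its triammonium salt
Conditions: (Bu4N)3HP2O7, MeCN, rt; then Dowex 50WX8 (NH4+ form), aq. NH4HCO3/iPrOH; cellulose chromatography
Reagents that add atoms: tris(tetrabutylammonium) hydrogen diphosphate, CCCC[N+](CCCC)(CCCC)CCCC.CCCC[N+](CCCC)(CCCC)CCCC.CCCC[N+](CCCC)(CCCC)CCCC.OP(=O)([O-])OP(=O)([O-])[O-]; ammonium hydrogencarbonate (ammonium counter-ions), [NH4+].OC(=O)[O-]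
Why: SN2 displacement of the primary allylic chloride by the diphosphate trianion in acetonitrile is the standard preparation of allylic diphosphates; cation exchange gives the water-soluble ammonium salt that terpene cyclases accept.

Step 3
Reactants: 3 (2E,6E)-farnesyl diphosphate, triammonium salt
Product: 4 (+)-α-longipinene, (4R,5R,10S,11R)-longipin-2-ene
Conditions: recombinant α-longipinene synthase (class 1 sesquiterpene cyclase), MgCl2 (10 mM), HEPES pH 7.5, DTT, 10% glycerol, pentane overlay, 30 °C; AgNO3–silica filtration
Reagents that add atoms: none
Why: In a class 1 terpene cyclase the aspartate-rich motifs hold three divalent magnesium ions that pull the diphosphate off C1 of 3 (farnesyl numbering for the chain in this and the next two sentences); the ion pair collapses to nerolidyl diphosphate so that the C2–C3 bond can rotate, and re-ionisation gives the cisoid allyl cation. The C10=C11 bond then attacks C1 (1,11-closure, eleven-membered ring, endo and anti-Markovnikov; longipinane bond C5–C6), and a 1,3-hydride shift from C1 to C10 returns the charge to the allyl system of the (2Z,6E)-humulyl cation. Attack of C6=C7 on C1 (1,6-closure, 6-exo for the new cyclohexene, Markovnikov; longipinane C5–C11) divides the large ring into the six- and seven-membered rings of the cis-fused himachalyl cation; its ring alkene C2=C3 closes onto the tertiary C7 cation (2,7-closure, 4-exo, Markovnikov; longipinane C4–C10) to give the tertiary longipinyl cation, which loses the proton on longipinane C2 to the departed diphosphate or an active-site base. The closest known reaction type is this same one: cation–olefin polycyclisation of farnesyl diphosphate by plant sesquiterpene synthases of the longifolene/longipinene family, of which α-longipinene is a recorded product. The four stereocentres C4, C5, C10 and C11 come from the single chiral fold that the active-site contour imposes on the achiral chain; the cis ring fusion fixed in the 1,6-closure leaves one face on which the cyclobutane can close, and the absolute sense is that of the enzyme. The selectivity required is product fidelity, meaning deprotonation at C2 in preference to exocyclic deprotonation (β-longipinene) or a 1,2-alkyl shift of the cyclobutylcarbinyl cation into the longibornyl and longifolyl series. Nothing in 3 secures this; it rests on the choice (and if needed mutagenesis) of the synthase, while the pentane layer withdraws the hydrocarbon as it forms.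

Step 4
Reactants: 4 (+)-α-longipinene
Product: 5 (4R,5S,10R,11R)-longipin-2-en-1-one
Conditions: CrO3, 3,5-dimethylpyrazole, CH2Cl2, −20 °C
Reagents that add atoms: chromium trioxide, O=[Cr](=O)=O
Why: Allylic oxidation by the hexavalent chromium–dimethylpyrazole complex at the only allylic methylene (C1), the same change that turns α-pinene into verbenone; the bridgehead C4–H and the C3 methyl do not compete, and no stereocentre is touched.

Step 5
Reactants: 5 (4R,5S,10R,11R)-longipin-2-en-1-one
Product: 6 (4R,5S,7S,10R,11R)-7-hydroxylongipin-2-en-1-one (C7 configuration not relied on)
Conditions: P450 BM3 variant (cell lysate), NADP+ (cat.), D-glucose, glucose dehydrogenase, air, KPi pH 8.0, 2% DMSO, 25 °C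
Reagents that add atoms: dioxygen, O=O
Why: P450 hydroxylation of an unactivated methylene by hydrogen abstraction and oxygen rebound at the ferryl (tetravalent iron) oxo haem is an established reaction of sesquiterpenoid ketones with panels of BM3 active-site variants. The enone deactivates C1–C4 and the cyclobutane C–H bonds are strong, so the choice lies among C7, C8 and C9 and is made by the variant. Rebound retains configuration, but either C7 epimer serves because step 6 erases the centre.

Step 6
Reactants: 6 7-hydroxylongipin-2-en-1-one
Product: 8 (4R,5S,10R,11R)-longipina-2,8-diene-1,7-dione, via longipin-2-ene-1,7-dione 7 (not isolated)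
Conditions: IBX (3 equiv), DMSO, 75 °C
Reagents that add atoms: none
Why: IBX oxidises the carbinol to ketone 7 and then dehydrogenates it through its enol by single-electron transfer (one-pot alcohol-to-enone conversion). Only C8 can enolise because C6 is quaternary, C10 is quaternary so no dienone can follow, and the C1 enone has only a bridgehead α′-hydrogen and is inert.

Step 7
Reactants: 8 longipina-2,8-diene-1,7-dione
Product: 10 (4R,5S,9S,10R,11R)-9-hydroxylongipin-2-ene-1,7-dione, via 9-pinacolboryl-longipin-2-ene-1,7-dione 9 (not isolated)
Conditions: CuCl (5 mol%), Josiphos ligand (the enantiomer that delivers boron to the C4 face), NaOtBu (10 mol%), B2pin2 (1.1 equiv), MeOH, THF, 0 °C to rt; then NaBO3·4H2O, THF/H2O, rt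
Reagents that add atoms: bis(pinacolato)diboron (boron of 9 only), CC1(C)OB(OC1(C)C)B1OC(C)(C)C(C)(C)O1; sodium perborate (oxygen on C9), [Na+].[Na+].O[B-]1(O)OO[B-](O)(O)OO1
Why: Copper-catalysed conjugate borylation of a cyclic enone: the borylcopper species (monovalent copper) adds across C8=C9 with boron on the β-carbon, methanol protonates the copper enolate, and perborate converts C–B into C–O with retention. The β,β-disubstituted C2=C3 enone is much slower. Because the substrate offers almost no facial bias, the chiral bisphosphine sets C9, placing boron and then oxygen on the C4 side (9S).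

Step 8
Reactants: 10 (9S)-9-hydroxylongipin-2-ene-1,7-dione
Product: 11 (4R,5S,7S,9S,10R,11R)-7,9-dihydroxylongipin-2-en-1-one
Conditions: Me4NBH(OAc)3, MeCN/AcOH (1:1), −30 to 0 °C
Reagents that add atoms: none
Why: Evans–Saksena reduction: the C9 hydroxyl replaces an acetate on boron and the hydride is passed to C7 through a six-membered chair-like transition state from the C4 face, so the new hydroxyl appears on the C11 face (7S, 1,3-anti). The reagent does not reduce ketones without this delivery, and the C9 oxygen cannot reach C1 because the C10–C9 and C11–C1 bonds are trans on the cyclobutane.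

Step 9
Reactants: 11 (7S,9S)-7,9-dihydroxylongipin-2-en-1-one; 12 angelic acid
Product: 14 (4R,5S,7S,9S,10R,11R)-7,9-bis(angeloyloxy)longipin-2-en-1-one, via angelic 2,4,6-trichlorobenzoic anhydride 13 (not isolated)
Conditions: 12 (6 equiv), 2,4,6-trichlorobenzoyl chloride, Et3N, toluene, rt; then 11, 80 °C
Reagents that add atoms: 2,4,6-trichlorobenzoyl chloride (aroyl group of 13 only; none of its atoms remain in 14), O=C(Cl)c1c(Cl)cc(Cl)cc1Cl
Why: Yamaguchi-type esterification: each alcohol attacks the angeloyl carbonyl of 13 because the aroyl carbonyl is shielded by two ortho chlorines. Leaving out a nucleophilic acyl-transfer catalyst avoids the addition–elimination path that turns angelate into tiglate. No stereocentre changes.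

## Compound list

1 | (2E,6E)-farnesol | CC(C)=CCC/C(C)=C/CC/C(C)=C/CO | starting material
2 | (2E,6E)-farnesyl chloride | CC(C)=CCC/C(C)=C/CC/C(C)=C/CCl | intermediate
3 | (2E,6E)-farnesyl diphosphate, triammonium salt | CC(C)=CCC/C(C)=C/CC/C(C)=C/COP(=O)([O-])OP(=O)([O-])[O-].[NH4+].[NH4+].[NH4+] | intermediate
4 | (+)-α-longipinene, (4R,5R,10S,11R)-longipin-2-ene | C1CC[C@@]2(C)[C@@H]3CC=C(C)[C@H]2[C@@H]3C1(C)C | intermediate
5 | (4R,5S,10R,11R)-longipin-2-en-1-one | C1CC[C@@]2(C)[C@@H]3C(=O)C=C(C)[C@H]2[C@@H]3C1(C)C | intermediate
6 | (4R,5S,7S,10R,11R)-7-hydroxylongipin-2-en-1-one (7S drawn; either C7 epimer serves) | O[C@H]1CC[C@@]2(C)[C@@H]3C(=O)C=C(C)[C@H]2[C@@H]3C1(C)C | intermediate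
7 | (4R,5S,10R,11R)-longipin-2-ene-1,7-dione (not isolated) | O=C1CC[C@@]2(C)[C@@H]3C(=O)C=C(C)[C@H]2[C@@H]3C1(C)C | intermediate
8 | (4R,5S,10R,11R)-longipina-2,8-diene-1,7-dione | O=C1C=C[C@@]2(C)[C@@H]3C(=O)C=C(C)[C@H]2[C@@H]3C1(C)C | intermediate
9 | (4R,5S,9S,10R,11R)-9-(4,4,5,5-tetramethyl-1,3,2-dioxaborolan-2-yl)longipin-2-ene-1,7-dione (not isolated) | O=C1C[C@H](B4OC(C)(C)C(C)(C)O4)[C@@]2(C)[C@@H]3C(=O)C=C(C)[C@H]2[C@@H]3C1(C)C | intermediate
10 | (4R,5S,9S,10R,11R)-9-hydroxylongipin-2-ene-1,7-dione | O=C1C[C@H](O)[C@@]2(C)[C@@H]3C(=O)C=C(C)[C@H]2[C@@H]3C1(C)C | intermediate
11 | (4R,5S,7S,9S,10R,11R)-7,9-dihydroxylongipin-2-en-1-one | O[C@H]1C[C@H](O)[C@@]2(C)[C@@H]3C(=O)C=C(C)[C@H]2[C@@H]3C1(C)C | intermediate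
12 | angelic acid, (Z)-2-methylbut-2-enoic acid | C/C=C(/C)C(=O)O | starting material
13 | angelic 2,4,6-trichlorobenzoic anhydride (not isolated) | C/C=C(/C)C(=O)OC(=O)c1c(Cl)cc(Cl)cc1Cl | intermediate
14 | (4R,5S,7S,9S,10R,11R)-7,9-bis[(Z)-2-methylbut-2-enoyloxy]longipin-2-en-1-one | C/C=C(/C)C(=O)O[C@H]1C[C@H](OC(=O)/C(C)=C\C)[C@@]2(C)[C@@H]3C(=O)C=C(C)[C@H]2[C@@H]3C1(C)C | target

## Step count and risk

Total step count: 9. Longest linear sequence: 9 steps (1 to 14); angelic acid 12 enters in step 9.

**Step 3 (key step).** The longipinyl cation may leak into other channels (exocyclic deprotonation, ring expansion to the longibornyl and longifolyl series). Turnover in vitro may also stall through product inhibition and precipitation of magnesium diphosphate, so that 4 becomes a minor hydrocarbon in a mixture of isomers. Fallback: run the same cyclisation as a fermentation in E. coli or yeast carrying a heterologous mevalonate pathway, a farnesyl diphosphate synthase and the (if necessary mutated) α-longipinene synthase under a dodecane overlay. Diphosphate 3 is then made inside the cell and never isolated, so steps 1 and 2 fall away. This fallback sets out from glucose and not from a numbered compound, and it rejoins the route at 4; it makes no new isolated compound.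

**Step 5.** The variant may hydroxylate the wrong methylene of the C7–C8–C9 strip, or the C3 methyl, because the strip has no intrinsic preference for C7. Fallback for the case of C9 attack: the mirror-image relay, which sets out from 5 and comes back at 11. A C9-selective variant gives 9-hydroxylongipin-2-en-1-one F1. IBX as in step 6 gives, through longipin-2-ene-1,9-dione F2, longipina-2,7-diene-1,9-dione F3. Copper-catalysed borylation with the ligand enantiomer that places boron on the C11 face of C7 gives 7-pinacolboryl-longipin-2-ene-1,9-dione F4, and perborate oxidation gives (7S)-7-hydroxylongipin-2-ene-1,9-dione F5. Evans–Saksena reduction then delivers hydride to C9 from the C11 face and leaves the C9 hydroxyl on the C4 face, which is diol 11. Hydroxylation at C8 is not rescued and must be screened out.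

**Step 7.** Borylcupration at the neopentyl β-carbon C9 may be slow, and the chiral pocket may discriminate the two nearly equivalent faces poorly next to the quaternary C10. Fallback, setting out from 8 and coming back at 10: Weitz–Scheffer epoxidation (H2O2, NaOH, MeOH, 0 °C), whose small nucleophile should reach C9 more easily, gives (8R,9R)-8,9-epoxylongipin-2-ene-1,7-dione F6. Reductive opening at the α-carbon with sodium phenylselenide (PhSeSePh, NaBH4, AcOH, EtOH) gives 10. The face is then no longer reagent-controlled, so this trades selectivity for reactivity and would lean on chromatography at the stage of 10.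

**Step 8.** Internal hydride delivery to the ketone next to the C6 gem-dimethyl carbon may be sluggish, and prolonged exposure to acetic acid may cause β-elimination of the C9 hydroxyl back to 8. Fallback, setting out from 10 and coming back at 11: Evans–Tishchenko reduction (acetaldehyde, SmI2 as precatalyst for the trivalent samarium alkoxide, THF, −10 °C). The hemiacetal formed on the C9 oxygen passes its hydride to C7 with the same 1,3-anti sense and gives (7S,9S)-9-acetoxy-7-hydroxylongipin-2-en-1-one F7; methanolysis (K2CO3, MeOH) releases 11.

**Step 9.** The second acylation of the hindered diol may be incomplete, and Z to E isomerisation to tiglate esters may set in during the long heating it needs. Fallback, setting out from 11 and coming back at 14: build the Z-alkene on the ester instead of transferring it. Acylation with 2-[bis(2,2,2-trifluoroethoxy)phosphoryl]propanoic acid (DCC, DMAP, CH2Cl2; this acid cannot isomerise) gives the 7,9-bis(phosphonopropanoate) F8. Still–Gennari olefination (KN(SiMe3)2, 18-crown-6, acetaldehyde, THF, −78 °C) then forms both (Z)-2-methylbut-2-enoates and gives 14.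

## Further compounds

F0 | step 3 | none | none
F1 | step 5 | (4R,5S,9S,10R,11R)-9-hydroxylongipin-2-en-1-one (9S drawn; either C9 epimer serves) | C1C[C@H](O)[C@@]2(C)[C@@H]3C(=O)C=C(C)[C@H]2[C@@H]3C1(C)C
F2 | step 5 | (4R,5S,10R,11R)-longipin-2-ene-1,9-dione | C1CC(=O)[C@@]2(C)[C@@H]3C(=O)C=C(C)[C@H]2[C@@H]3C1(C)C
F3 | step 5 | (4R,5S,10R,11R)-longipina-2,7-diene-1,9-dione | C1=CC(=O)[C@@]2(C)[C@@H]3C(=O)C=C(C)[C@H]2[C@@H]3C1(C)C
F4 | step 5 | (4R,5S,7S,10R,11R)-7-(4,4,5,5-tetramethyl-1,3,2-dioxaborolan-2-yl)longipin-2-ene-1,9-dione | B4(OC(C)(C)C(C)(C)O4)[C@H]1CC(=O)[C@@]2(C)[C@@H]3C(=O)C=C(C)[C@H]2[C@@H]3C1(C)C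
F5 | step 5 | (4R,5S,7S,10R,11R)-7-hydroxylongipin-2-ene-1,9-dione | O[C@H]1CC(=O)[C@@]2(C)[C@@H]3C(=O)C=C(C)[C@H]2[C@@H]3C1(C)C
F6 | step 7 | (4R,5S,8R,9R,10R,11R)-8,9-epoxylongipin-2-ene-1,7-dione | O=C1[C@@H]4O[C@@H]4[C@@]2(C)[C@@H]3C(=O)C=C(C)[C@H]2[C@@H]3C1(C)C
F7 | step 8 | (4R,5S,7S,9S,10R,11R)-9-acetoxy-7-hydroxylongipin-2-en-1-one | O[C@H]1C[C@H](OC(C)=O)[C@@]2(C)[C@@H]3C(=O)C=C(C)[C@H]2[C@@H]3C1(C)C
F8 | step 9 | (4R,5S,7S,9S,10R,11R)-7,9-bis{2-[bis(2,2,2-trifluoroethoxy)phosphoryl]propanoyloxy}longipin-2-en-1-one (epimers at the phosphonate α-carbons) | CC(C(=O)O[C@H]1C[C@H](OC(=O)C(C)P(=O)(OCC(F)(F)F)OCC(F)(F)F)[C@@]2(C)[C@@H]3C(=O)C=C(C)[C@H]2[C@@H]3C1(C)C)P(=O)(OCC(F)(F)F)OCC(F)(F)F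
A1 | alternative 1 | (2E,4S,6S,8E,10S)-4,6-bis[(tert-butyldimethylsilyl)oxy]-3,7,7,10-tetramethylcyclodeca-2,8-dien-1-one | O=C1/C=C(C)/[C@@H](O[Si](C)(C)C(C)(C)C)C[C@H](O[Si](C)(C)C(C)(C)C)C(C)(C)/C=C/[C@@H]1C
A2 | alternative 1 | 7,9-bis[(tert-butyldimethylsilyl)oxy]-2-norlongipinan-1-one (tricyclic bicyclo[2.1.1]hexan-2-one) | CC(C)(C)[Si](C)(C)O[C@H]1C[C@H](O[Si](C)(C)C(C)(C)C)[C@@]2(C)[C@@H]3C(=O)[C@@H](C)[C@H]2[C@@H]3C1(C)C
A3 | alternative 2 | 4,6-dimethyl-7-(2-methyl-3-oxobutan-2-yl)-2-oxobicyclo[3.1.1]hept-3-ene-6-carbaldehyde (8,9-seco form of 10, core configured as in 14) | O=C[C@@]2(C)[C@@H]3C(=O)C=C(C)[C@H]2[C@@H]3C(C)(C)C(C)=O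
A4 | alternative 2 | (4R,5S,9S,10R,11R)-9-hydroxylongipin-2-ene-1,7-dione (identical with 10) | O=C1C[C@H](O)[C@@]2(C)[C@@H]3C(=O)C=C(C)[C@H]2[C@@H]3C1(C)C
A5 | alternative 3 | methyl 5-methylspiro[tricyclo[4.1.0.0(2,7)]heptane-3,2'-[1,3]dioxolane]-1-carboxylate (core configured as in 14) | COC(=O)[C@]12[C@@H]3C4(OCCO4)C[C@H](C)[C@H]1[C@H]23
A6 | alternative 3 | (E)-1,3-bis[(tert-butyldimethylsilyl)oxy]-4-methylpenta-1,3-diene | CC(C)=C(O[Si](C)(C)C(C)(C)C)/C=C/O[Si](C)(C)C(C)(C)C
A7 | alternative 3 | tricyclic 7-ketone with C9 tert-butyldimethylsilyl ether, C10 methyl ester and C1 dioxolane | O=C1C[C@H](O[Si](C)(C)C(C)(C)C)[C@@]2(C(=O)OC)[C@@H]3C4(OCCO4)C[C@H](C)[C@H]2[C@@H]3C1(C)C
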